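**Retrosynthetic overview**

1. Prokinawan 17 comes from the fully protected flavanone 16 by one acidic global deprotection (two MOM ethers, two tert-butyl carbonates, one triethylsilyl ether).
2. 16 comes from (S)-β-lactone 13 and aryl fluoride 10. The pyranone ring (ring C) is made by two-atom expansion of the oxetan-2-one ring: its O–CH(Ar)–CH2–C(=O) atoms become O1, C2, C3 and C4, and C4a/C8a of ring A are inserted into its acyl C–O bond (C4–C4a by acylation of an aryllithium, O1–C8a by SNAr).
3. Enabling feature: O1–C2–C3–C4(=O) of ring C is a β-lactone pattern with the only stereocentre on its carbinol carbon. Ring A of 10 is symmetric about the F/C6 axis, so its two ring C–H (future C4a and C8) are equivalent and both flanked by F and OMOM; C6- versus C8-substitution is decided by symmetry, and F ends ortho to the new ketone.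
4. 10 comes from 5-fluororesorcinol bis-MOM ether 8 and allylic bromide 6 (ortho-lithiation/allylation); 6 comes from geranyl acetate by Markovnikov hydration of the distal olefin; 13 comes from aldehyde 12 and ketene (catalytic asymmetric [2+2]).
5. Order of ring formation: rings A and B are bought as arenes; the oxetanone ring is formed in step 8 and expanded to ring C in step 9.

Key step: step 9

Assumption: O-trimethylsilylquinidine is taken to deliver the (4S)-lactone, by analogy with the facial preference of quinidine-derived ammonium enolates in ketene–aldehyde cycloadditions; if the sense proves opposite, O-trimethylsilylquinine is used instead.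

**Route**

Step 1
Reactants: 1 geranyl acetate
Product: 3 (2E)-7-hydroxy-3,7-dimethyloct-2-en-1-yl acetate, via organomercurial 2 (not isolated)
Conditions: Hg(OAc)2, THF/H2O (1:1), rt; then NaBH4, aq NaOH, 0 °C
Reagents that add atoms: water, O
Why: Markovnikov oxymercuration–demercuration should take place at the electron-rich 6,7-olefin, the 2,3-olefin being deactivated by the allylic acetate, so the tertiary alcohol is installed with the E-olefin untouched and no stereocentre remains after reduction of the C–Hg bond.

Step 2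
Reactants: 3 (2E)-7-hydroxy-3,7-dimethyloct-2-en-1-yl acetate
Product: 4 (2E)-3,7-dimethyl-7-(triethylsilyloxy)oct-2-en-1-yl acetate
Conditions: TESOTf, 2,6-lutidine, CH2Cl2, −78 → 0 °C
Reagents that add atoms: triethylsilyl trifluoromethanesulfonate (TESOTf), CC[Si](CC)(CC)OS(=O)(=O)C(F)(F)F
Why: Silyl ether protection of the hindered tertiary alcohol with the silyl triflate masks the only acidic proton of the side chain before the organolithium steps.

Step 3
Reactants: 4 (2E)-3,7-dimethyl-7-(triethylsilyloxy)oct-2-en-1-yl acetate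
Product: 5 (2E)-3,7-dimethyl-7-(triethylsilyloxy)oct-2-en-1-ol
Conditions: K2CO3 (cat.), MeOH, 0 °C → rt
Reagents that add atoms: none
Why: Base-catalysed transesterification (Zemplén-type methanolysis) removes the acetate, the tertiary silyl ether being stable to K2CO3/MeOH.

Step 4
Reactants: 5 (2E)-3,7-dimethyl-7-(triethylsilyloxy)oct-2-en-1-ol
Product: 6 (2E)-1-bromo-3,7-dimethyl-7-(triethylsilyloxy)oct-2-ene
Conditions: CBr4, PPh3, CH2Cl2, 0 °C
Reagents that add atoms: carbon tetrabromide, BrC(Br)(Br)Br
Why: The Appel reaction converts the primary allylic alcohol into the bromide by SN2 displacement under near-neutral conditions, which should keep the E geometry and the silyl ether.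

Step 5
Reactants: 7 5-fluorobenzene-1,3-diol
Product: 8 1-fluoro-3,5-bis(methoxymethoxy)benzene
Conditions: MOMCl, i-Pr2NEt, CH2Cl2, 0 °C → rt
Reagents that add atoms: chloromethyl methyl ether (MOMCl), COCCl
Why: Williamson-type O-alkylation of both phenols installs two acid-labile acetal ethers that are also strong ortho-directing groups for the two lithiations to come.

Step 6
Reactants: 8 1-fluoro-3,5-bis(methoxymethoxy)benzene; 6 (2E)-1-bromo-3,7-dimethyl-7-(triethylsilyloxy)oct-2-ene
Product: 10 5-fluoro-1,3-bis(methoxymethoxy)-2-[(2E)-3,7-dimethyl-7-(triethylsilyloxy)oct-2-en-1-yl]benzene, via aryllithium 9 (not isolated)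
Conditions: n-BuLi, THF, −40 °C; CuI (10 mol %), then 6, −78 °C → rt
Reagents that add atoms: none
Why: Directed ortho-metalation by n-BuLi is expected at the only position flanked by two coordinating OMOM groups (preferred over the F/OMOM-flanked positions under coordination control), and copper-catalysed SN2 allylation of 9 with the primary bromide then places the side chain on the symmetry axis of the ring with the E-olefin retained.

Step 7
Reactants: 11 3,4-dihydroxybenzaldehyde
Product: 12 3,4-bis(tert-butoxycarbonyloxy)benzaldehyde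
Conditions: Boc2O, DMAP (cat.), MeCN, rt
Reagents that add atoms: di-tert-butyl dicarbonate (Boc2O), CC(C)(C)OC(=O)OC(=O)OC(C)(C)C
Why: DMAP-catalysed O-acylation turns the catechol into a bis(tert-butyl carbonate), which makes the aryl group electron-poor (a stable 4-aryl β-lactone, a more reactive aldehyde) and is acid-labile for the last step.

Step 8
Reactants: 12 3,4-bis(tert-butoxycarbonyloxy)benzaldehyde
Product: 13 (4S)-4-[3,4-bis(tert-butoxycarbonyloxy)phenyl]oxetan-2-one
Conditions: AcCl, i-Pr2NEt, O-trimethylsilylquinidine (10 mol %), LiClO4, CH2Cl2/Et2O, −78 °C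
Reagents that add atoms: acetyl chloride, CC(Cl)=O
Why: In this catalytic asymmetric ketene–aldehyde [2+2] cycloaddition (Wynberg-type acyl halide–aldehyde cyclocondensation) the alkaloid-bound ammonium enolate of the ketene made in situ should add to one face of the LiClO4-activated aldehyde and lactonise, so the C4 stereocentre (the future C2 of the flavanone) is set by the catalyst.

Step 9
Reactants: 10 5-fluoro-1,3-bis(methoxymethoxy)-2-[(2E)-3,7-dimethyl-7-(triethylsilyloxy)oct-2-en-1-yl]benzene; 13 (4S)-4-[3,4-bis(tert-butoxycarbonyloxy)phenyl]oxetan-2-one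
Product: 16 (2S)-2-[3,4-bis(tert-butoxycarbonyloxy)phenyl]-5,7-bis(methoxymethoxy)-6-[(2E)-3,7-dimethyl-7-(triethylsilyloxy)oct-2-en-1-yl]chroman-4-one, via aryllithium 14 (not isolated), via lithium keto-alkoxide 15 (not isolated)
Conditions: n-BuLi, THF, −78 °C; cannulate into 13, THF, −78 °C; then DMPU, −78 → 0 °C
Reagents that add atoms: none
Why: Proposed new method: ortho-lithiation of 10 between F and OMOM gives 14, an aryne equivalent with a nucleophilic C4a and an electrophilic C8a, which should add to the strained lactone carbonyl of 13; the adduct collapses with acyl–O cleavage to the keto-alkoxide 15, whose alkoxide then displaces fluoride at C8a, now ortho to the new ketone, so that the C4a–C8a unit is inserted into the O1–C4 bond and the four-membered ring is expanded by two atoms to the pyranone. The closest known reaction types are the two-atom ring expansions by aryne insertion into acyl σ-bonds, the acylation of aryllithiums by lactones, and the intramolecular SNAr etherification of ortho-fluoroaryl ketones. The six-membered ring is closed by addition–elimination at C8a through a Meisenheimer complex delocalised into the C4 carbonyl (formally 6-endo-trig, with lithium-assisted departure of fluoride as LiF). No new stereocentre is formed: C2 is the lactone carbinol carbon, none of its bonds is made or broken, and the S configuration should be carried over unchanged. The step needs chemoselective attack at the lactone carbonyl over the two aryl carbonates and over α-deprotonation, which the ring strain and unhindered carbonyl of 13, the low temperature and the inverse addition are expected to secure, and it needs ring closure to outrun retro-aldol cleavage of 15, for which the lithium chelate, DMPU and the C–F bond activated by the ortho-acyl and two meta-alkoxy groups are relied on. Regiochemistry (6- versus 8-substitution) cannot err, because the lithiated carbon is the only kind of ring C–H in 10.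

Step 10
Reactants: 16 (2S)-2-[3,4-bis(tert-butoxycarbonyloxy)phenyl]-5,7-bis(methoxymethoxy)-6-[(2E)-3,7-dimethyl-7-(triethylsilyloxy)oct-2-en-1-yl]chroman-4-one
Product: 17 prokinawan
Conditions: 3 M aq HCl/MeOH, 40 °C
Reagents that add atoms: none
Why: Acid-catalysed acetal methanolysis (MOM), tert-butyl carbonate acidolysis and silyl ether solvolysis should occur in one global deprotection under conditions in which C2 has no base-mediated ring-opening pathway and is therefore not expected to epimerise.

**Compound list**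

1 | geranyl acetate, (2E)-3,7-dimethylocta-2,6-dien-1-yl acetate | C/C(=C\COC(C)=O)CCC=C(C)C | starting material
2 | (2E)-6-(acetoxymercurio)-7-hydroxy-3,7-dimethyloct-2-en-1-yl acetate (racemic at C6) | C/C(=C\COC(C)=O)CCC([Hg]OC(C)=O)C(C)(C)O | intermediate
3 | (2E)-7-hydroxy-3,7-dimethyloct-2-en-1-yl acetate | C/C(=C\COC(C)=O)CCCC(C)(C)O | intermediate
4 | (2E)-3,7-dimethyl-7-(triethylsilyloxy)oct-2-en-1-yl acetate | C/C(=C\COC(C)=O)CCCC(C)(C)O[Si](CC)(CC)CC | intermediate
5 | (2E)-3,7-dimethyl-7-(triethylsilyloxy)oct-2-en-1-ol | C/C(=C\CO)CCCC(C)(C)O[Si](CC)(CC)CC | intermediate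
6 | (2E)-1-bromo-3,7-dimethyl-7-(triethylsilyloxy)oct-2-ene | C/C(=C\CBr)CCCC(C)(C)O[Si](CC)(CC)CC | intermediate
7 | 5-fluorobenzene-1,3-diol (5-fluororesorcinol) | Oc1cc(O)cc(F)c1 | starting material
8 | 1-fluoro-3,5-bis(methoxymethoxy)benzene | COCOc1cc(F)cc(OCOC)c1 | intermediate
9 | [4-fluoro-2,6-bis(methoxymethoxy)phenyl]lithium | [Li]c1c(OCOC)cc(F)cc1OCOC | intermediate
10 | 5-fluoro-1,3-bis(methoxymethoxy)-2-[(2E)-3,7-dimethyl-7-(triethylsilyloxy)oct-2-en-1-yl]benzene | C/C(=C\Cc1c(OCOC)cc(F)cc1OCOC)CCCC(C)(C)O[Si](CC)(CC)CC | intermediate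
11 | 3,4-dihydroxybenzaldehyde | O=Cc1ccc(O)c(O)c1 | starting material
12 | 3,4-bis(tert-butoxycarbonyloxy)benzaldehyde | O=Cc1ccc(OC(=O)OC(C)(C)C)c(OC(=O)OC(C)(C)C)c1 | intermediate
13 | (4S)-4-[3,4-bis(tert-butoxycarbonyloxy)phenyl]oxetan-2-one | O=C1C[C@@H](c2ccc(OC(=O)OC(C)(C)C)c(OC(=O)OC(C)(C)C)c2)O1 | intermediate
14 | {6-fluoro-2,4-bis(methoxymethoxy)-3-[(2E)-3,7-dimethyl-7-(triethylsilyloxy)oct-2-en-1-yl]phenyl}lithium | C/C(=C\Cc1c(OCOC)cc(F)c([Li])c1OCOC)CCCC(C)(C)O[Si](CC)(CC)CC | intermediate
15 | lithium (1S)-1-[3,4-bis(tert-butoxycarbonyloxy)phenyl]-3-{6-fluoro-2,4-bis(methoxymethoxy)-3-[(2E)-3,7-dimethyl-7-(triethylsilyloxy)oct-2-en-1-yl]phenyl}-3-oxopropan-1-olate | C/C(=C\Cc1c(OCOC)cc(F)c(C(=O)C[C@@H](c2ccc(OC(=O)OC(C)(C)C)c(OC(=O)OC(C)(C)C)c2)O[Li])c1OCOC)CCCC(C)(C)O[Si](CC)(CC)CC | intermediate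
16 | (2S)-2-[3,4-bis(tert-butoxycarbonyloxy)phenyl]-5,7-bis(methoxymethoxy)-6-[(2E)-3,7-dimethyl-7-(triethylsilyloxy)oct-2-en-1-yl]chroman-4-one | C/C(=C\Cc1c(OCOC)cc2c(c1OCOC)C(=O)C[C@@H](c1ccc(OC(=O)OC(C)(C)C)c(OC(=O)OC(C)(C)C)c1)O2)CCCC(C)(C)O[Si](CC)(CC)CC | intermediate
17 | prokinawan, (2S)-2-(3,4-dihydroxyphenyl)-5,7-dihydroxy-6-[(2E)-7-hydroxy-3,7-dimethyloct-2-en-1-yl]chroman-4-one | C/C(=C\Cc1c(O)cc2c(c1O)C(=O)C[C@@H](c1ccc(O)c(O)c1)O2)CCCC(C)(C)O | target

**Step count and risks**

Total step count: 10. Longest linear sequence: 7 steps (steps 1, 2, 3, 4, 6, 9, 10).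

Steps most likely to fail:

Step 9 (proposed new method). The aryllithium may deprotonate the lactone alpha to the carbonyl instead of adding to it, a Boc group may be transferred to the alkoxide, or the lithium aldolate may undergo retro-aldol cleavage before the ring closes, which would erode the enantiomeric purity. The fallback uses known, stepwise, acyclic chemistry and sets out from 13. The lactone is opened with MeNHOMe·HCl/Me2AlCl (CH2Cl2, 0 °C) to the Weinreb amide (3S)-3-[3,4-bis(tert-butoxycarbonyloxy)phenyl]-3-hydroxy-N-methoxy-N-methylpropanamide F1. This is silylated (TESOTf, 2,6-lutidine) to (3S)-3-[3,4-bis(tert-butoxycarbonyloxy)phenyl]-N-methoxy-N-methyl-3-(triethylsilyloxy)propanamide F2. Aryllithium 14, generated from 10 as in step 9, is then acylated by F2 (Weinreb ketone synthesis, −78 °C) to the β-silyloxy ketone (3S)-3-[3,4-bis(tert-butoxycarbonyloxy)phenyl]-1-{6-fluoro-2,4-bis(methoxymethoxy)-3-[(2E)-3,7-dimethyl-7-(triethylsilyloxy)oct-2-en-1-yl]phenyl}-3-(triethylsilyloxy)propan-1-one F3, so that no free aldolate exists at the C–C bond-forming stage. Fluoride (CsF, DMF, rt) then cleaves the secondary benzylic silyl ether, and the liberated alkoxide closes onto C8a by fluoride-mediated SNAr of the silyl ether. The fallback comes back to the route at 16.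

Step 8. The ammonium enolate may turn over slowly with an aromatic aldehyde, or the facial selectivity may be insufficient. The fallback sets out from 12. Roskamp homologation with benzyl diazoacetate (SnCl2 cat., CH2Cl2) gives benzyl 3-[3,4-bis(tert-butoxycarbonyloxy)phenyl]-3-oxopropanoate F4. Noyori hydrogenation with RuCl2[(R)-BINAP] (H2, EtOH) should give benzyl (3S)-3-[3,4-bis(tert-butoxycarbonyloxy)phenyl]-3-hydroxypropanoate F5. Hydrogenolysis of the benzyl ester (H2, Pd/C, EtOAc) gives (3S)-3-[3,4-bis(tert-butoxycarbonyloxy)phenyl]-3-hydroxypropanoic acid F6. Lactonisation by carboxyl activation (PhSO2Cl, pyridine, 0 °C), which leaves the carbinol configuration untouched, comes back to the route at 13.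

Step 10. Acid may promote cyclisation of the side-chain olefin onto the 5- or 7-hydroxyl to a chroman, or solvolysis and dehydration of the tertiary alcohol. The fallback sets out from 16 and replaces the protic acid by a two-stage aprotic unmasking. TMSOTf/2,2′-bipyridyl (CH2Cl2, 0 °C; then water) converts the aryl MOM ethers through pyridinium salts and cleaves the tert-butyl carbonates without a Brønsted acid, to give the tetraphenol that still carries the side-chain silyl ether, (2S)-2-(3,4-dihydroxyphenyl)-5,7-dihydroxy-6-[(2E)-3,7-dimethyl-7-(triethylsilyloxy)oct-2-en-1-yl]chroman-4-one F7. Et3N·3HF (THF, rt) then removes the silyl group, and the fallback comes back to the route at 17.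

Further compounds
F1 | step 9 | (3S)-3-[3,4-bis(tert-butoxycarbonyloxy)phenyl]-3-hydroxy-N-methoxy-N-methylpropanamide | CON(C)C(=O)C[C@@H](c1ccc(OC(=O)OC(C)(C)C)c(OC(=O)OC(C)(C)C)c1)O
F2 | step 9 | (3S)-3-[3,4-bis(tert-butoxycarbonyloxy)phenyl]-N-methoxy-N-methyl-3-(triethylsilyloxy)propanamide | CON(C)C(=O)C[C@@H](c1ccc(OC(=O)OC(C)(C)C)c(OC(=O)OC(C)(C)C)c1)O[Si](CC)(CC)CC
F3 | step 9 | (3S)-3-[3,4-bis(tert-butoxycarbonyloxy)phenyl]-1-{6-fluoro-2,4-bis(methoxymethoxy)-3-[(2E)-3,7-dimethyl-7-(triethylsilyloxy)oct-2-en-1-yl]phenyl}-3-(triethylsilyloxy)propan-1-one | C/C(=C\Cc1c(OCOC)cc(F)c(C(=O)C[C@@H](c2ccc(OC(=O)OC(C)(C)C)c(OC(=O)OC(C)(C)C)c2)O[Si](CC)(CC)CC)c1OCOC)CCCC(C)(C)O[Si](CC)(CC)CC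
F4 | step 8 | benzyl 3-[3,4-bis(tert-butoxycarbonyloxy)phenyl]-3-oxopropanoate | O=C(CC(=O)c1ccc(OC(=O)OC(C)(C)C)c(OC(=O)OC(C)(C)C)c1)OCc1ccccc1
F5 | step 8 | benzyl (3S)-3-[3,4-bis(tert-butoxycarbonyloxy)phenyl]-3-hydroxypropanoate | O=C(C[C@@H](c1ccc(OC(=O)OC(C)(C)C)c(OC(=O)OC(C)(C)C)c1)O)OCc1ccccc1
F6 | step 8 | (3S)-3-[3,4-bis(tert-butoxycarbonyloxy)phenyl]-3-hydroxypropanoic acid | O=C(O)C[C@@H](c1ccc(OC(=O)OC(C)(C)C)c(OC(=O)OC(C)(C)C)c1)O
F7 | step 10 | (2S)-2-(3,4-dihydroxyphenyl)-5,7-dihydroxy-6-[(2E)-3,7-dimethyl-7-(triethylsilyloxy)oct-2-en-1-yl]chroman-4-one | C/C(=C\Cc1c(O)cc2c(c1O)C(=O)C[C@@H](c1ccc(O)c(O)c1)O2)CCCC(C)(C)O[Si](CC)(CC)CC
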